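**Plan**
- Retrosynthesis: cut the ester between O12′ of the seco-acid half and C1 of the lactone half; cut C5–C6 (sp2–sp3) in both halves to reach one dienyl iodide and a C6 bromide; in the lactone half cut C2(=O)–C3 of the oxetan-2-one and read the CH2OH on C3 as a cleaved vinyl group.
- Enabling feature: in the oxetan-2-one (O1, C2, C3, C4) the ring oxygen sits on C4 and a one-carbon branch on C3, so a vinyl group on C3 makes C3 an allyl terminus beside an alkoxide; a cis-2-vinyloxirane plus one CO delivered by iron is the whole ring.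
- Forward, lactone half: bromo aldehyde → cis-vinyl epoxide → π-allyl tricarbonyliron lactone complex → oxidative C2–C3 closure to the trans-lactone → vinyl to CH2OH → nickel coupling with the dienyl iodide.
- Forward, seco-acid half and union: the same bromo aldehyde → β-keto ester → anti hydroxymethyl aldol unit → nickel coupling with the same dienyl iodide; then esterification of the two halves and one global deprotection.
- Stereochemistry: C7 in both halves from (R)-3-bromo-2-methylpropan-1-ol; lactone C4 from the chloroallylborane (isopinocampheyl groups from (+)-α-pinene), C3 by inversion (iron entry) then retention (closure); C12′ from (S)-BINAP–Ru hydrogenation and C13′ from the anti-selective dianion hydroxymethylation; the 2E bond from the starting enynol, the 4E bond from syn-hydrozirconation and geometry-retentive coupling.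

Key step: step 9

Remark: as drawn, the seco-acid half is 12S,13S and the lactone half is 3R,4R in the ring (both anti, opposite absolute sense), so the two halves are made with opposite reagent control. C1–C14 number each dienoic acid chain (primed for the seco-acid half); ring positions are O1, C2, C3, C4 of the oxetan-2-one.

**Dienyl iodide**

Step 1
Reactants: 1 (E)-3-methylpent-2-en-4-yn-1-ol
Product: 2 (E)-3-methylhex-2-en-4-yn-1-ol
Conditions: n-BuLi (2.1 equiv), THF, −78 → 0 °C; MeI, −78 °C → rt
Reagents that add atoms: iodomethane, CI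
Why: Double deprotonation gives the alkoxide–acetylide, and in THF only the acetylide carbon should be methylated (C-alkylation of a terminal alkyne), the E alkene being untouched.

Step 2
Reactants: 2 (E)-3-methylhex-2-en-4-yn-1-ol
Product: 3 (2E,4E)-5-iodo-3-methylhexa-2,4-dien-1-ol
Conditions: Cp2Zr(H)Cl (2.3 equiv), THF, rt, dark; then I2, 0 °C
Reagents that add atoms: iodine, II
Why: Schwartz hydrozirconation should add Zr–H syn across the internal alkyne with zirconium on the less hindered, methyl-bearing carbon (the first equivalent is spent on the hydroxyl), and iodinolysis with retention should give the 4E iodoalkene.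

Step 3
Reactants: 3 (2E,4E)-5-iodo-3-methylhexa-2,4-dien-1-ol
Product: 5 (2E,4E)-5-iodo-3-methylhexa-2,4-dienoic acid, via dienal 4 (not isolated)
Conditions: MnO2, CH2Cl2, rt; filter; then NaClO2, NaH2PO4, 2-methylbut-2-ene, t-BuOH/H2O, 0 °C → rt
Reagents that add atoms: sodium chlorite, [Na+].[O-]Cl=O
Why: Allylic oxidation with MnO2 should stop at the dienal, and Pinnick oxidation should take it to the acid without touching the vinyl iodide or the alkene geometry.

Step 4
Reactants: 5 (2E,4E)-5-iodo-3-methylhexa-2,4-dienoic acid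
Product: 6 tert-butyl (2E,4E)-5-iodo-3-methylhexa-2,4-dienoate
Conditions: tert-butyl 2,2,2-trichloroacetimidate, BF3·OEt2 (cat.), CH2Cl2/cyclohexane, rt
Reagents that add atoms: tert-butyl 2,2,2-trichloroacetimidate, CC(C)(C)OC(=N)C(Cl)(Cl)Cl
Why: Acid-catalysed tert-butylation with the trichloroacetimidate is an esterification without base, which should avoid deconjugation of the β-methyl dienoic acid.

**Common bromo aldehyde**

Step 5
Reactants: 7 (R)-3-bromo-2-methylpropan-1-ol
Product: 9 (R)-8-bromo-7-methyloct-1-ene, via triflate 8 (not isolated)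
Conditions: Tf2O, 2,6-lutidine, CH2Cl2, −78 °C; then pent-4-enylmagnesium bromide, CuBr·SMe2 (5 mol%), Et2O/THF, −40 → 0 °C
Reagents that add atoms: pent-4-enylmagnesium bromide, C=CCCC[Mg]Br
Why: In copper-catalysed sp3–sp3 coupling with a Grignard reagent the primary triflate is far more reactive than the primary bromide, so the chain should grow at C8 only, and the stereocentre is not involved.

Step 6
Reactants: 9 (R)-8-bromo-7-methyloct-1-ene
Product: 10 (R)-7-bromo-6-methylheptanal
Conditions: O3, CH2Cl2, −78 °C; then PPh3, −78 °C → rt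
Reagents that add atoms: ozone, [O-][O+]=O
Why: Ozonolysis with reductive work-up cleaves the terminal alkene to the C12 aldehyde while the alkyl bromide is inert.

**Lactone half**

Step 7
Reactants: 10 (R)-7-bromo-6-methylheptanal
Product: 12 (2R,3S)-2-[(5R)-6-bromo-5-methylhexyl]-3-ethenyloxirane (cis), via syn-chlorohydrin 11 (not isolated)
Conditions: allyl chloride, LiN(c-C6H11)2, (−)-Ipc2BOMe, Et2O/THF, −95 °C; BF3·OEt2; then 10, −95 °C; HOCH2CH2NH2 work-up; then DBU, CH2Cl2, rt
Reagents that add atoms: allyl chloride, ClCC=C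
Why: Allylboration with the (Z)-γ-chloroallylborane carrying isopinocampheyl groups from (+)-α-pinene should pass through a chair transition state that attacks the Si face of the aldehyde and gives the syn chlorohydrin (3R,4R), and base-induced SN2 closure with inversion at the chlorine-bearing carbon should give the cis epoxide.

Step 8
Reactants: 12 (2R,3S)-2-[(5R)-6-bromo-5-methylhexyl]-3-ethenyloxirane
Product: 13 π-allyl tricarbonyliron lactone complex (endo/exo mixture)
Conditions: Fe2(CO)9 (1.8 equiv), THF, rt, dark, argon; filtration through Celite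
Reagents that add atoms: diiron nonacarbonyl, O=C1[Fe]2(=C=O)(=C=O)(=C=O)C(=O)[Fe]1(=C=O)(=C=O)(=C=O)C2=O
Why: Fe(CO)4 released from Fe2(CO)9 in THF should bind the vinyl group anti to the oxirane C–O bond and open the ring in an SN2′ sense, after which the alkoxide adds to a CO ligand (formation of a π-allyl tricarbonyliron lactone complex); C4 is retained, iron sits on the face of C3 opposite to the former C–O bond, and the s-cis and s-trans conformers give endo and exo isomers with the same configuration at both carbons.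

Step 9
Reactants: 13 π-allyl tricarbonyliron lactone complex (endo/exo mixture)
Product: 14 (3R,4R)-4-[(5R)-6-bromo-5-methylhexyl]-3-ethenyloxetan-2-one
Conditions: (NH4)2Ce(NO3)6 (5 equiv), MeCN, −30 °C → rt
Reagents that add atoms: none
Why: One-electron oxidation of the iron centre by tetravalent cerium labilises the complex, and the alkoxycarbonyl ligand couples with the adjacent allyl terminus C3 by reductive elimination (ligand coupling), iron and three CO being lost. The closest known reaction type is the oxidative demetalation of π-allyl tricarbonyliron lactone complexes to β-lactones. The oxetan-2-one is closed as a contraction of the five-membered ferracycle (Fe, C2, O1, C4, C3) to the four-membered ring by C2–C3 bond formation, formally a 4-exo attack of the acyl carbon on the proximal allyl terminus. C4 is not touched and keeps the configuration set in step 7; C3 receives the acyl carbon on the face that carries iron (retention), and since iron entered anti to the oxirane C–O bond in step 8 (inversion), the cis epoxide maps onto the trans (3R,4R) lactone from both the endo and the exo isomer. The step needs proximal over distal coupling (four-membered ring against the six-membered δ-lactone): C2 and C3 are already held 1,3 within the ferracycle, whereas the distal CH2 can be reached only from the anti-configured allyl isomer through a ring with a cis alkene, and fast oxidation at low temperature should keep the least-motion path. The alkyl bromide and the remote methyl stereocentre are inert to the oxidant.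

Step 10
Reactants: 14 (3R,4R)-4-[(5R)-6-bromo-5-methylhexyl]-3-ethenyloxetan-2-one
Product: 15 (3R,4R)-4-[(5R)-6-bromo-5-methylhexyl]-3-(hydroxymethyl)oxetan-2-one
Conditions: O3, CH2Cl2/MeOH, −78 °C; then NaBH4, −78 → −30 °C; AcOH quench
Reagents that add atoms: ozone, [O-][O+]=O
Why: Ozonolysis of the only alkene with in situ borohydride reduction at low temperature should turn the vinyl group into CH2OH before the intermediate α-formyl lactone can epimerise, and C3 keeps its configuration because no bond to it is broken.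

Step 11
Reactants: 15 (3R,4R)-4-[(5R)-6-bromo-5-methylhexyl]-3-(hydroxymethyl)oxetan-2-one
Product: 16 (3R,4R)-4-[(5R)-6-bromo-5-methylhexyl]-3-{[(tert-butyldimethylsilyl)oxy]methyl}oxetan-2-one
Conditions: TBSOTf, 2,6-lutidine, CH2Cl2, −78 °C
Reagents that add atoms: tert-butyldimethylsilyl triflate, CC(C)(C)[Si](C)(C)OS(=O)(=O)C(F)(F)F
Why: Silyl ether formation with the silyl triflate and a hindered base at low temperature avoids nucleophiles that could open the lactone.

Step 12
Reactants: 16 (3R,4R)-4-[(5R)-6-bromo-5-methylhexyl]-3-{[(tert-butyldimethylsilyl)oxy]methyl}oxetan-2-one; 6 tert-butyl (2E,4E)-5-iodo-3-methylhexa-2,4-dienoate (1.5 equiv)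
Product: 17 tert-butyl (2E,4E,7R)-11-[(2R,3R)-3-{[(tert-butyldimethylsilyl)oxy]methyl}-4-oxooxetan-2-yl]-3,5,7-trimethylundeca-2,4-dienoate
Conditions: NiBr2·DME (10 mol%), 4,4′-di-tert-butyl-2,2′-bipyridine (10 mol%), NaI (25 mol%), Zn dust (2 equiv), DMA, rt
Reagents that add atoms: none
Why: In this nickel-catalysed reductive cross-electrophile coupling, zerovalent nickel inserts into the C–I bond of 6, the alkyl radical from the bromide is captured and reductive elimination forms C5–C6 with retention of the 4E geometry, under non-basic conditions that the lactone and the silyl ether should tolerate.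

Step 13
Reactants: 17 tert-butyl ester of O-TBS-hymeglusin (as named in step 12)
Product: 19 (2E,4E,7R)-11-[(2R,3R)-3-{[(tert-butyldimethylsilyl)oxy]methyl}-4-oxooxetan-2-yl]-3,5,7-trimethylundeca-2,4-dienoic acid, via trimethylsilyl ester 18 (not isolated)
Conditions: TMSOTf, 2,6-lutidine, CH2Cl2, 0 °C; then pH 4 aqueous work-up
Reagents that add atoms: none
Why: TMSOTf/2,6-lutidine should convert the tert-butyl ester into the silyl ester by loss of isobutene (Lewis acid-mediated ester cleavage) while the primary TBS ether stays, and aqueous work-up frees the acid.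

**Seco-acid half**

Step 14
Reactants: 10 (R)-7-bromo-6-methylheptanal
Product: 20 tert-butyl (8R)-9-bromo-8-methyl-3-oxononanoate
Conditions: tert-butyl diazoacetate, SnCl2 (10 mol%), CH2Cl2, rt
Reagents that add atoms: tert-butyl diazoacetate, CC(C)(C)OC(=O)C=[N+]=[N-]
Why: In the Roskamp reaction the diazo ester adds to the Lewis acid-activated aldehyde and a 1,2-hydride shift with loss of N2 gives the β-keto ester directly.

Step 15
Reactants: 20 tert-butyl (8R)-9-bromo-8-methyl-3-oxononanoate
Product: 21 tert-butyl (3S,8R)-9-bromo-3-hydroxy-8-methylnonanoate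
Conditions: H2 (10 bar), RuCl2[(S)-BINAP] (1 mol%), MeOH, 50 °C
Reagents that add atoms: none
Why: Noyori asymmetric hydrogenation of the chelated β-keto ester should set C3 as S with the (S)-BINAP ligand, and the alkyl bromide should not be reduced.

Step 16
Reactants: 21 tert-butyl (3S,8R)-9-bromo-3-hydroxy-8-methylnonanoate
Product: 22 tert-butyl (2S,3S,8R)-9-bromo-3-hydroxy-2-(hydroxymethyl)-8-methylnonanoate
Conditions: LiN(i-Pr)2 (2.3 equiv), THF, −78 → −20 °C; then CH2O (monomer in THF), −78 → −40 °C
Reagents that add atoms: formaldehyde, C=O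
Why: In this Fráter–Seebach reaction the chelated lithium alkoxide–enolate dianion should be attacked by formaldehyde on the face opposite to the C3 side chain, which sets C2 anti to the hydroxyl (2S).

Step 17
Reactants: 22 tert-butyl (2S,3S,8R)-9-bromo-3-hydroxy-2-(hydroxymethyl)-8-methylnonanoate
Product: 23 tert-butyl (2S,3S,8R)-9-bromo-2-{[(tert-butyldimethylsilyl)oxy]methyl}-3-hydroxy-8-methylnonanoate
Conditions: TBSCl (1.1 equiv), imidazole, CH2Cl2, −20 → 0 °C
Reagents that add atoms: tert-butyldimethylsilyl chloride, CC(C)(C)[Si](C)(C)Cl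
Why: Selective silyl ether formation is expected because the primary hydroxyl reacts much faster than the hindered secondary one.

Step 18
Reactants: 23 tert-butyl (2S,3S,8R)-9-bromo-2-{[(tert-butyldimethylsilyl)oxy]methyl}-3-hydroxy-8-methylnonanoate; 6 tert-butyl (2E,4E)-5-iodo-3-methylhexa-2,4-dienoate (1.5 equiv)
Product: 24 di-tert-butyl (2E,4E,7R,12S,13S)-13-{[(tert-butyldimethylsilyl)oxy]methyl}-12-hydroxy-3,5,7-trimethyltetradeca-2,4-dienedioate
Conditions: NiBr2·DME (10 mol%), 4,4′-di-tert-butyl-2,2′-bipyridine (10 mol%), NaI (25 mol%), Zn dust (2 equiv), DMA, rt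
Reagents that add atoms: none
Why: The same nickel-catalysed reductive cross-electrophile coupling as in step 12 should form C5′–C6′ with retention of the 4E geometry, and it tolerates the free secondary alcohol and both esters.

**Union and deprotection**

Step 19
Reactants: 19 O-TBS-hymeglusin (acid, as named in step 13); 24 di-tert-butyl (2E,4E,7R,12S,13S)-13-{[(tert-butyldimethylsilyl)oxy]methyl}-12-hydroxy-3,5,7-trimethyltetradeca-2,4-dienedioate
Product: 25 di-tert-butyl (2E,4E,7R,12S,13S)-13-{[(tert-butyldimethylsilyl)oxy]methyl}-12-{[(2E,4E,7R)-11-((2R,3R)-3-{[(tert-butyldimethylsilyl)oxy]methyl}-4-oxooxetan-2-yl)-3,5,7-trimethylundeca-2,4-dienoyl]oxy}-3,5,7-trimethyltetradeca-2,4-dienedioate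
Conditions: 2-methyl-6-nitrobenzoic anhydride, DMAP, Et3N, CH2Cl2, rt
Reagents that add atoms: none
Why: In this Shiina esterification the mixed anhydride of the dienoic acid acylates the hindered secondary alcohol under DMAP catalysis, with retention at C12′ because the alcohol C–O bond is not broken.

Step 20
Reactants: 25 fully protected ester (as named in step 19)
Product: 26 target
Conditions: TFA/CH2Cl2/H2O (10:10:1), 0 °C → rt
Reagents that add atoms: none
Why: Acidolysis should remove both tert-butyl esters (as isobutene) and both primary silyl ethers in one operation, under conditions that oxetan-2-ones and the dienoate ester are expected to survive.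

**Compound list**
1 | (E)-3-methylpent-2-en-4-yn-1-ol | C#C/C(C)=C/CO | starting material
2 | (E)-3-methylhex-2-en-4-yn-1-ol | CC#C/C(C)=C/CO | intermediate
3 | (2E,4E)-5-iodo-3-methylhexa-2,4-dien-1-ol | CC(=C\CO)/C=C(\C)I | intermediate
4 | (2E,4E)-5-iodo-3-methylhexa-2,4-dienal (not isolated) | CC(=C\C=O)/C=C(\C)I | intermediate
5 | (2E,4E)-5-iodo-3-methylhexa-2,4-dienoic acid | CC(=C\C(=O)O)/C=C(\C)I | intermediate
6 | tert-butyl (2E,4E)-5-iodo-3-methylhexa-2,4-dienoate | CC(=C\C(=O)OC(C)(C)C)/C=C(\C)I | intermediate
7 | (R)-3-bromo-2-methylpropan-1-ol | BrC[C@H](C)CO | starting material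
8 | (R)-3-bromo-2-methylpropyl trifluoromethanesulfonate (not isolated) | BrC[C@H](C)COS(=O)(=O)C(F)(F)F | intermediate
9 | (R)-8-bromo-7-methyloct-1-ene | BrC[C@H](C)CCCCC=C | intermediate
10 | (R)-7-bromo-6-methylheptanal | BrC[C@H](C)CCCCC=O | intermediate
11 | (3R,4R,9R)-10-bromo-3-chloro-9-methyldec-1-en-4-ol (syn; not isolated) | BrC[C@H](C)CCCC[C@@H](O)[C@H](Cl)C=C | intermediate
12 | (2R,3S)-2-[(5R)-6-bromo-5-methylhexyl]-3-ethenyloxirane (cis) | BrC[C@H](C)CCCC[C@H]1O[C@H]1C=C | intermediate
13 | π-allyl tricarbonyliron lactone complex: Fe(CO)3 bound η3 to C1–C3 of the (4R,9R)-10-bromo-9-methyldec-1-en-4-yl chain and σ to the carbonyl carbon of an O–C(=O) bridge on O4; iron on the face of C3 opposite to the former oxirane oxygen; endo/exo mixture | O=C1O[C@H](CCCC[C@@H](C)CBr)[C@H]2[CH]3[CH2][Fe]123(=C=O)(=C=O)=C=O | intermediate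
14 | (3R,4R)-4-[(5R)-6-bromo-5-methylhexyl]-3-ethenyloxetan-2-one | BrC[C@H](C)CCCC[C@H]1OC(=O)[C@@H]1C=C | intermediate
15 | (3R,4R)-4-[(5R)-6-bromo-5-methylhexyl]-3-(hydroxymethyl)oxetan-2-one | BrC[C@H](C)CCCC[C@H]1OC(=O)[C@@H]1CO | intermediate
16 | (3R,4R)-4-[(5R)-6-bromo-5-methylhexyl]-3-{[(tert-butyldimethylsilyl)oxy]methyl}oxetan-2-one | BrC[C@H](C)CCCC[C@H]1OC(=O)[C@@H]1CO[Si](C)(C)C(C)(C)C | intermediate
17 | tert-butyl (2E,4E,7R)-11-[(2R,3R)-3-{[(tert-butyldimethylsilyl)oxy]methyl}-4-oxooxetan-2-yl]-3,5,7-trimethylundeca-2,4-dienoate | CC(=C\C(=O)OC(C)(C)C)/C=C(\C)C[C@H](C)CCCC[C@H]1OC(=O)[C@@H]1CO[Si](C)(C)C(C)(C)C | intermediate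
18 | trimethylsilyl (2E,4E,7R)-11-[(2R,3R)-3-{[(tert-butyldimethylsilyl)oxy]methyl}-4-oxooxetan-2-yl]-3,5,7-trimethylundeca-2,4-dienoate (not isolated) | CC(=C\C(=O)O[Si](C)(C)C)/C=C(\C)C[C@H](C)CCCC[C@H]1OC(=O)[C@@H]1CO[Si](C)(C)C(C)(C)C | intermediate
19 | (2E,4E,7R)-11-[(2R,3R)-3-{[(tert-butyldimethylsilyl)oxy]methyl}-4-oxooxetan-2-yl]-3,5,7-trimethylundeca-2,4-dienoic acid (O-TBS-hymeglusin) | CC(=C\C(=O)O)/C=C(\C)C[C@H](C)CCCC[C@H]1OC(=O)[C@@H]1CO[Si](C)(C)C(C)(C)C | intermediate
20 | tert-butyl (8R)-9-bromo-8-methyl-3-oxononanoate | BrC[C@H](C)CCCCC(=O)CC(=O)OC(C)(C)C | intermediate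
21 | tert-butyl (3S,8R)-9-bromo-3-hydroxy-8-methylnonanoate | BrC[C@H](C)CCCC[C@H](O)CC(=O)OC(C)(C)C | intermediate
22 | tert-butyl (2S,3S,8R)-9-bromo-3-hydroxy-2-(hydroxymethyl)-8-methylnonanoate | BrC[C@H](C)CCCC[C@H](O)[C@H](CO)C(=O)OC(C)(C)C | intermediate
23 | tert-butyl (2S,3S,8R)-9-bromo-2-{[(tert-butyldimethylsilyl)oxy]methyl}-3-hydroxy-8-methylnonanoate | BrC[C@H](C)CCCC[C@H](O)[C@H](CO[Si](C)(C)C(C)(C)C)C(=O)OC(C)(C)C | intermediate
24 | di-tert-butyl (2E,4E,7R,12S,13S)-13-{[(tert-butyldimethylsilyl)oxy]methyl}-12-hydroxy-3,5,7-trimethyltetradeca-2,4-dienedioate | CC(=C\C(=O)OC(C)(C)C)/C=C(\C)C[C@H](C)CCCC[C@H](O)[C@H](CO[Si](C)(C)C(C)(C)C)C(=O)OC(C)(C)C | intermediate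
25 | di-tert-butyl (2E,4E,7R,12S,13S)-13-{[(tert-butyldimethylsilyl)oxy]methyl}-12-{[(2E,4E,7R)-11-((2R,3R)-3-{[(tert-butyldimethylsilyl)oxy]methyl}-4-oxooxetan-2-yl)-3,5,7-trimethylundeca-2,4-dienoyl]oxy}-3,5,7-trimethyltetradeca-2,4-dienedioate | CC(=C\C(=O)OC(C)(C)C)/C=C(\C)C[C@H](C)CCCC[C@H](OC(=O)/C=C(C)/C=C(\C)C[C@H](C)CCCC[C@H]1OC(=O)[C@@H]1CO[Si](C)(C)C(C)(C)C)[C@H](CO[Si](C)(C)C(C)(C)C)C(=O)OC(C)(C)C | intermediate
26 | target | CC(=C\C(=O)O)/C=C(\C)C[C@H](C)CCCC[C@H](OC(=O)/C=C(C)/C=C(\C)C[C@H](C)CCCC[C@H]1OC(=O)[C@@H]1CO)[C@H](CO)C(=O)O | target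

**Step count**
Total steps: 20. Longest linear sequence: 11 steps (steps 5–13, then 19 and 20, from compound 7).

**Steps most likely to fail**

Step 9 (key step). The oxidised complex may couple at the distal allyl terminus and close the six-membered δ-lactone, or lose CO and iron before the C–C bond forms. The fallback closes the same ring by classical C–O lactonisation. It sets out from β-keto ester 20: hydrogenation with RuCl2[(R)-BINAP] should give tert-butyl (3R,8R)-9-bromo-3-hydroxy-8-methylnonanoate F1. Dianion hydroxymethylation (LiN(i-Pr)2, then CH2O) should give the anti diol tert-butyl (2R,3R,8R)-9-bromo-3-hydroxy-2-(hydroxymethyl)-8-methylnonanoate F2, and selective silylation (TBSCl, imidazole) the primary silyl ether F3. TMSOTf/2,6-lutidine should give the bis(trimethylsilyl) intermediate F4, which on aqueous work-up frees the β-hydroxy acid F5. PhSO2Cl in pyridine at 0 °C then closes the oxetan-2-one by carboxyl activation, and the route is rejoined at compound 16.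

Step 12. Zerovalent nickel may insert into the alkyl C–O bond of the strained lactone, radical side reactions may consume the bromide, and either partner may homocouple. The fallback replaces the reductive coupling by a polar organometallic one. It sets out from compound 16: zinc insertion (Zn dust, LiCl, THF, 50 °C) should give the alkylzinc bromide F6, and palladium-catalysed Negishi coupling with iodide 6 (Pd(OAc)2, SPhos, THF, rt) returns to compound 17.

Step 19. Acylation of the hindered secondary hydroxyl next to the branched C13′ may be slow, and the activated β-methyl dienoic acid may deconjugate or isomerise at the 2E bond through a vinylketene. The fallback changes the order of bond formation: the ester is made with the small acid and the halves are joined at C5–C6. It sets out from alcohol 24, which is acylated with iodo acid 5 (2-methyl-6-nitrobenzoic anhydride, DMAP, Et3N) to the iodo dienoyl ester F7. Nickel-catalysed reductive coupling of this iodide with lactone bromide 16 under the conditions of step 12 returns to compound 25.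

**Further compounds**
F1 | step 9 | tert-butyl (3R,8R)-9-bromo-3-hydroxy-8-methylnonanoate | BrC[C@H](C)CCCC[C@@H](O)CC(=O)OC(C)(C)C
F2 | step 9 | tert-butyl (2R,3R,8R)-9-bromo-3-hydroxy-2-(hydroxymethyl)-8-methylnonanoate | BrC[C@H](C)CCCC[C@@H](O)[C@@H](CO)C(=O)OC(C)(C)C
F3 | step 9 | tert-butyl (2R,3R,8R)-9-bromo-2-{[(tert-butyldimethylsilyl)oxy]methyl}-3-hydroxy-8-methylnonanoate | BrC[C@H](C)CCCC[C@@H](O)[C@@H](CO[Si](C)(C)C(C)(C)C)C(=O)OC(C)(C)C
F4 | step 9 | trimethylsilyl (2R,3R,8R)-9-bromo-2-{[(tert-butyldimethylsilyl)oxy]methyl}-8-methyl-3-[(trimethylsilyl)oxy]nonanoate (not isolated) | BrC[C@H](C)CCCC[C@@H](O[Si](C)(C)C)[C@@H](CO[Si](C)(C)C(C)(C)C)C(=O)O[Si](C)(C)C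
F5 | step 9 | (2R,3R,8R)-9-bromo-2-{[(tert-butyldimethylsilyl)oxy]methyl}-3-hydroxy-8-methylnonanoic acid | BrC[C@H](C)CCCC[C@@H](O)[C@@H](CO[Si](C)(C)C(C)(C)C)C(=O)O
F6 | step 12 | bromo{(2R)-6-[(2R,3R)-3-{[(tert-butyldimethylsilyl)oxy]methyl}-4-oxooxetan-2-yl]-2-methylhexyl}zinc | Br[Zn]C[C@H](C)CCCC[C@H]1OC(=O)[C@@H]1CO[Si](C)(C)C(C)(C)C
F7 | step 19 | di-tert-butyl (2E,4E,7R,12S,13S)-13-{[(tert-butyldimethylsilyl)oxy]methyl}-12-{[(2E,4E)-5-iodo-3-methylhexa-2,4-dienoyl]oxy}-3,5,7-trimethyltetradeca-2,4-dienedioate | CC(=C\C(=O)OC(C)(C)C)/C=C(\C)C[C@H](C)CCCC[C@H](OC(=O)/C=C(C)/C=C(\C)I)[C@H](CO[Si](C)(C)C(C)(C)C)C(=O)OC(C)(C)C
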